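## The problem

Glisoflavone (11) has no stereocenter, so the synthesis is a matter of regiochemistry and of the order in which sensitive groups appear. Three placements must come out right: ring B on C3 and not on C2 of the pyranone ring C, a methyl ether on O5 beside the carbonyl while O7 stays a free phenol, and a 3-methylbut-2-enyl chain on C5' next to the C3'/C4' catechol. The prenyl olefin is attacked by electrophilic oxidants and, under protic or Lewis acid, is captured by the neighbouring 4'-hydroxyl to give a 2,2-dimethylchroman. The catechol is oxidised to the ortho-quinone by metal oxidants and, once deprotonated, by air; ring C opens at C2 under strong base. With no stereocenter present, nothing can be relayed from one center to another, and control has to come from the substitution pattern of the two aromatic building blocks. The feature that makes the key step possible is the oxygen on C4', para to C1'. It makes ring B a good migrating group from the β-carbon to the α-carbon of a chalcone, and the 2'-hydroxyl of ring A is then placed to close O1–C2 onto the old β-carbon. The plan therefore has to keep oxidant away from olefin and free catechol, and acid away from the finished prenylphenol.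

## Retrosynthesis

**11 from 10.** The last operation should uncover three phenols and touch nothing else, so the three O–acetyl bonds of triacetate 10 are cut. Acetal, benzyl or methyl ethers would need acid, hydrogen or a boron halide here, which would close the chroman, reduce the olefin or strip the O5 methyl group. Aryl acetates fall to catalytic carbonate in methanol. 10 is no simpler than 11 in skeleton. The forward step only has to be faster than base attack at C2 of ring C and has to be run without air.

**10 from 8 and 9.** The C5'–CH2 bond is cut to aryl bromide 8 and prenylstannane 9. A Claisen rearrangement from O4' would deliver the chain through its tertiary end, and a Friedel–Crafts prenylation would choose the more nucleophilic ring A. Carrying the prenyl group through from the aldehyde is excluded, because the olefin would survive neither the thallium oxidant nor the hydrochloric acid of the ring closure. A bromine atom is inert to both and is already present in aldehyde 3. The coupling must insert palladium into a bromide flanked by an acetoxy group and must transfer the allylic group through its CH2 end.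

**8 from 7.** The same three O–acetyl bonds are cut again, back to triol 7. The esters make ring B poorer in electrons for oxidative addition, keep phenoxides away from palladium and protect the catechol from oxidation at 95 °C. They also fix the mild final deprotection. This costs steps 5 and 7 and buys an end game without acid.

**7 from 5 through 6.** O1–C2 and C3–C1' are cut, which is the reverse of a 1,2-shift of ring B followed by ring closure, and leads to 2'-hydroxychalcone 5. The neighbouring cuts are weaker here. A deoxybenzoin approach would acylate a phloroglucinol monomethyl ether with poor control between its two kinds of free position. A 3-halochromone cross-coupling would need a boron partner that also carries the bromine. The chalcone draws both rings from simple carbonyl compounds, and the O5-methyl/O7-hydroxyl pattern comes with ketone 1. The forward step must let ring B migrate faster than the 2'-hydroxyl can close to an aurone, must leave ring A alone, and must leave no oxidant behind when the catechol is unmasked.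

**5 from 2 and 4.** The Cα=Cβ bond is cut to methyl ketone 2 and aldehyde 4. A crossed aldol condensation is the obvious forward reaction, since 4 cannot enolise. It has to tolerate the free chelated hydroxyl of 2, which is needed later as O1.

**2 from 1, and 4 from 3.** Only O–CH2 bonds of methoxymethyl (MOM) ethers are cut. MOM ethers survive hydroxide, should last through the short thallium stage and leave in the acid stage of the key step without a separate operation. In 1 the hydroxyl ortho to the acetyl group is hydrogen-bonded and stays free under carbonate.

## Roads not taken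

**Alternative 1:** Ring B would be built last by cutting C3'–C4' and C5'–C6'. The bromopyranone A2, which already carries the chromone on C5, would undergo a [4+2] cycloaddition with the prenyl-bearing siloxyalkyne A3. The bridged lactone would lose carbon dioxide to give the arene A1.
- Merits: the prenyl chain arrives attached through the correct carbon, so no allyl-metal regiochemistry arises. The polarity is matched, since the nucleophilic alkyne carbon meets C6 of the pyranone and the oxygen-bearing carbon meets the brominated C3. No thallium is used.
- Weak points: A1 carries bromine on C3', where the target has a hydroxyl. A carbon–bromine to carbon–oxygen exchange would have to be run beside the prenyl olefin and two silyl ethers. A2 needs its own synthesis, joining a chromone to one position of a dihalogenated pyranone. A3 is a moisture-sensitive ynol ether that has to be made by homologation.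
- Comparison: on prenyl regiochemistry this road is better. The chosen plan sets against it a ring B whose two oxygens and halogen come from one commercial aldehyde, a much shorter sequence, and a metathesis fallback that removes the regiochemical doubt at the cost of one step.

**Alternative 2:** Ring C would be closed by cutting O1–C8a, C4–C4a and O1–C2. CsF would release an aryne from the silyl triflate A5. The carboxylate of the methoxyacrylic acid A6 would add at the carbon remote from the methoxy group, and the aryl anion next to the methoxy group would take the acyl carbon. The new phenoxide would then displace methoxide at C2 to give A4.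
- Merits: the route is convergent and forms three bonds in one operation. The regiochemistry is dictated by the methoxy group beside the aryne. There is no thallium and no late cross-coupling.
- Weak points: A4 holds three MOM ethers next to a prenyl group, so the final unmasking needs acid in the presence of the prenylphenol that cyclises to the chroman. A5 needs several steps to differentiate three oxygens of a phloroglucinol and to place silicon. A6 needs a prenylated arylacetic ester, formylation, O-methylation and hydrolysis. Protonation of the aryl anion, giving a plain aryl ester, competes with acyl transfer to the weakly electrophilic vinylogous carbonate carbonyl.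
- Comparison: in convergence and reagent hazard this road is better. The chosen plan sets against it seven steps from catalogue compounds and a deprotection free of acid.

**Alternative 3:** Ring A would be built last by cutting C5–C6. Mg(OMe)2 in methanol would open the lactone ring of the pyranopyrandione A8 to a methyl ester on C4a and an acetonyl group on C8a. The methyl ketone enolate would then close onto the ester to give the 5,7-diol A7.
- Merits: ring A comes from the cheap lactone A9, the folding is that of a polyketide, and no heavy-metal oxidant is needed.
- Weak points: A7 has both O5 and O7 free, and the target needs the methyl group on the chelated, less reactive O5. That means protection of O7, forced methylation of O5 and deprotection, followed by acid removal of MOM groups beside the prenyl chain. Methoxide can also attack C2 of ring C in A8.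
- Comparison: in cost of materials and reagent hazard this road is equal or better. The chosen plan sets against it that the O5/O7 differentiation is bought with ketone 1 and costs no steps.

Key step: step 4

Assumption: ketone 1, aldehyde 3 and stannane 9 are catalogue compounds and are used as bought.

## Steps

Step 1
Reactants: 1 1-(2,4-dihydroxy-6-methoxyphenyl)ethanone
Product: 2 1-[2-hydroxy-6-methoxy-4-(methoxymethoxy)phenyl]ethanone
Conditions: MOMCl (1.1 equiv), K2CO3, acetone, 0 °C to rt
Reagents that add atoms: chloromethyl methyl ether (MOMCl), COCCl
Why: O-alkylation to a MOM ether; the 2-hydroxyl is hydrogen-bonded to the acetyl carbonyl and is the weaker nucleophile under carbonate, so one equivalent of reagent should go to the 4-hydroxyl.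

Step 2
Reactants: 3 3-bromo-4,5-dihydroxybenzaldehyde
Product: 4 3-bromo-4,5-bis(methoxymethoxy)benzaldehyde
Conditions: MOMCl (2.6 equiv), K2CO3 (4 equiv), acetone, 0 °C to 45 °C
Reagents that add atoms: chloromethyl methyl ether (MOMCl), COCCl
Why: Double MOM ether formation on an acidic catechol (aldehyde para, bromine ortho); excess reagent should cover both oxygens, and the aldehyde is inert to carbonate.

Step 3
Reactants: 2 1-[2-hydroxy-6-methoxy-4-(methoxymethoxy)phenyl]ethanone; 4 3-bromo-4,5-bis(methoxymethoxy)benzaldehyde
Product: 5 (E)-3-[3-bromo-4,5-bis(methoxymethoxy)phenyl]-1-[2-hydroxy-6-methoxy-4-(methoxymethoxy)phenyl]prop-2-en-1-one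
Conditions: KOH (50% aq.), EtOH, 0 °C to rt; then aq. NH4Cl
Reagents that add atoms: none
Why: Claisen–Schmidt condensation (crossed aldol, E1cB dehydration); 4 has no α-hydrogen and the conjugated (E)-enone is the thermodynamic product. MOM ethers and the aryl bromide are stable to hydroxide, and the buffered work-up avoids acid closure to the flavanone.

Step 4
Reactants: 5 (E)-3-[3-bromo-4,5-bis(methoxymethoxy)phenyl]-1-[2-hydroxy-6-methoxy-4-(methoxymethoxy)phenyl]prop-2-en-1-one
Product: 7 3-(3-bromo-4,5-dihydroxyphenyl)-7-hydroxy-5-methoxychromen-4-one, via rearranged dimethyl acetal 6 (not isolated)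
Conditions: Tl(NO3)3·3H2O (1.0 equiv), MeOH/HC(OMe)3 (3:1), rt, dark; filter TlNO3; then 10% aq. HCl, 55 °C
Reagents that add atoms: none
Why: Oxidative rearrangement of a 2'-hydroxychalcone by Tl(NO3)3 in methanol followed by acid closure is a known isoflavone synthesis and is the closest precedent. Trivalent thallium bonds to Cα of the enone while methanol adds to the benzylic Cβ; when the weak C–Tl bond breaks and monovalent thallium leaves, ring B bridges Cα and Cβ through a phenonium ion and ends on Cα (bond C3–C1'), and the oxocarbenium ion left on Cβ takes a second methanol to give acetal 6. Aqueous HCl ionises the acetal, the 2'-hydroxyl closes ring C on the oxocarbenium carbon in a 6-exo-trig mode (bond O1–C2), methanol is lost across C2–C3, and the three MOM acetals are exchanged to dimethoxymethane. No stereocenter is set: the one carbon that is stereogenic in 6 becomes the planar C3. The step needs migration of ring B to win over closure to an aurone and over attack of thallium on ring A; the oxygen on C4' para to the migrating carbon, the acetal-forming medium (methanol plus orthoformate, which also takes up the water of the hydrate) and the hydrogen bond that ties the 2'-hydroxyl to the carbonyl all favour migration. One equivalent of oxidant is used so that no trivalent thallium is left when the catechol is unmasked, and bromine, inert to thallium, holds the place of the prenyl group.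

Step 5
Reactants: 7 3-(3-bromo-4,5-dihydroxyphenyl)-7-hydroxy-5-methoxychromen-4-one
Product: 8 7-acetoxy-3-(3,4-diacetoxy-5-bromophenyl)-5-methoxychromen-4-one
Conditions: Ac2O, pyridine, DMAP (cat.), 0 °C to rt
Reagents that add atoms: acetic anhydride, CC(=O)OC(C)=O
Why: DMAP-catalysed O-acetylation; none of the three phenols is chelated, since O5 is a methyl ether. The acetates lower the electron density of ring B before oxidative addition and can be removed later without acid.

Step 6
Reactants: 8 7-acetoxy-3-(3,4-diacetoxy-5-bromophenyl)-5-methoxychromen-4-one; 9 tributyl(3-methylbut-2-enyl)stannane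
Product: 10 7-acetoxy-3-[3,4-diacetoxy-5-(3-methylbut-2-enyl)phenyl]-5-methoxychromen-4-one
Conditions: Pd(PPh3)4 (5 mol %), DMF (degassed), 95 °C
Reagents that add atoms: none
Why: Stille coupling of an aryl bromide with an allylic stannane; zerovalent palladium inserts into C5'–Br, the prenyl group is transferred, and reductive elimination at the unsubstituted CH2 terminus should give the linear 3-methylbut-2-enyl arene, as known for prenylation of halogenated flavonoid acetates. The neutral medium leaves the acetates and the pyranone untouched.

Step 7
Reactants: 10 7-acetoxy-3-[3,4-diacetoxy-5-(3-methylbut-2-enyl)phenyl]-5-methoxychromen-4-one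
Product: 11 glisoflavone, 3-[3,4-dihydroxy-5-(3-methylbut-2-enyl)phenyl]-7-hydroxy-5-methoxychromen-4-one
Conditions: K2CO3 (0.3 equiv), MeOH (degassed), 0 °C to rt, Ar; then aq. NH4Cl
Reagents that add atoms: none
Why: Base-catalysed methanolysis (transesterification) of aryl acetates; the aryloxide leaving groups make it fast with substoichiometric carbonate, so ring C should not be opened. The absence of acid keeps the 4'-hydroxyl from adding to the prenyl olefin, and degassed solvent protects the catecholate from air.

## Compound list

1 | 1-(2,4-dihydroxy-6-methoxyphenyl)ethanone (2',4'-dihydroxy-6'-methoxyacetophenone) | CC(=O)c1c(O)cc(O)cc1OC | starting material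
2 | 1-[2-hydroxy-6-methoxy-4-(methoxymethoxy)phenyl]ethanone | CC(=O)c1c(O)cc(OCOC)cc1OC | intermediate
3 | 3-bromo-4,5-dihydroxybenzaldehyde | O=Cc1cc(O)c(O)c(Br)c1 | starting material
4 | 3-bromo-4,5-bis(methoxymethoxy)benzaldehyde | O=Cc1cc(Br)c(OCOC)c(OCOC)c1 | intermediate
5 | (E)-3-[3-bromo-4,5-bis(methoxymethoxy)phenyl]-1-[2-hydroxy-6-methoxy-4-(methoxymethoxy)phenyl]prop-2-en-1-one | COCOc1cc(O)c(C(=O)/C=C/c2cc(Br)c(OCOC)c(OCOC)c2)c(OC)c1 | intermediate
6 | 2-[3-bromo-4,5-bis(methoxymethoxy)phenyl]-1-[2-hydroxy-6-methoxy-4-(methoxymethoxy)phenyl]-3,3-dimethoxypropan-1-one (racemic; formed in the flask in step 4, not isolated) | COCOc1cc(O)c(C(=O)C(C(OC)OC)c2cc(Br)c(OCOC)c(OCOC)c2)c(OC)c1 | intermediate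
7 | 3-(3-bromo-4,5-dihydroxyphenyl)-7-hydroxy-5-methoxychromen-4-one | COc1cc(O)cc2occ(-c3cc(O)c(O)c(Br)c3)c(=O)c12 | intermediate
8 | 7-acetoxy-3-(3,4-diacetoxy-5-bromophenyl)-5-methoxychromen-4-one | COc1cc(OC(C)=O)cc2occ(-c3cc(OC(C)=O)c(OC(C)=O)c(Br)c3)c(=O)c12 | intermediate
9 | tributyl(3-methylbut-2-enyl)stannane | CCCC[Sn](CCCC)(CCCC)CC=C(C)C | starting material
10 | 7-acetoxy-3-[3,4-diacetoxy-5-(3-methylbut-2-enyl)phenyl]-5-methoxychromen-4-one | COc1cc(OC(C)=O)cc2occ(-c3cc(OC(C)=O)c(OC(C)=O)c(CC=C(C)C)c3)c(=O)c12 | intermediate
11 | glisoflavone, 3-[3,4-dihydroxy-5-(3-methylbut-2-enyl)phenyl]-7-hydroxy-5-methoxychromen-4-one | COc1cc(O)cc2occ(-c3cc(O)c(O)c(CC=C(C)C)c3)c(=O)c12 | target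

## Step count and least certain steps

Total step count: 7. Longest linear sequence: 6 steps (steps 1 or 2, then 3 to 7).

**Step 4 (key step).**
- What may go wrong: the nitric acid released in the thallium stage may remove MOM groups early, after which the oxidant attacks the exposed phenols. The 2'-hydroxyl may capture the thallated intermediate (aurone pathway), because the bromine atom and the out-of-plane twist of the doubly flanked 4-OMOM group lower the migratory aptitude of ring B. The freed catechol may be oxidised by nitric acid or leftover oxidant during the acid stage.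
- Adjustments within the same pathway: a bicarbonate wash of crude 6 before the acid stage, or PhI(OAc)2 in place of Tl(NO3)3.
- Fallback: this uses a different mechanism, the 1,2-acyl shift of a chalcone epoxide, with no oxidant at the rearrangement stage. It sets out from 2 and returns at 7. Ketone 2 would be protected at its chelated hydroxyl (NaH, MOMCl, DMF) to give 1-[2-methoxy-4,6-bis(methoxymethoxy)phenyl]ethanone F1. Condensation with 4 (KOH, EtOH) would give (E)-3-[3-bromo-4,5-bis(methoxymethoxy)phenyl]-1-[2-methoxy-4,6-bis(methoxymethoxy)phenyl]prop-2-en-1-one F2. Weitz–Scheffer epoxidation (H2O2, NaOH, MeOH/THF) would give racemic trans-[3-[3-bromo-4,5-bis(methoxymethoxy)phenyl]oxiran-2-yl]-[2-methoxy-4,6-bis(methoxymethoxy)phenyl]methanone F3. BF3·OEt2 in CH2Cl2 would open the epoxide at the benzylic carbon and shift the aroyl group to it, giving racemic 2-[3-bromo-4,5-bis(methoxymethoxy)phenyl]-3-[2-methoxy-4,6-bis(methoxymethoxy)phenyl]-3-oxopropanal F4, whose formyl carbon is the future C2. Methanolic HCl would then remove the four MOM groups and close ring C by cyclodehydration to 7. MOM loss already at the BF3 stage would be of no consequence.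

**Step 6.**
- What may go wrong: the prenyl group may be transferred through its tertiary terminus, giving the 1,1-dimethylallyl isomer. Oxidative addition into the hindered, oxygen-flanked bromide may be slow, with protodebromination taking over. Acetyl groups may be lost at 95 °C.
- Fallback: the three-carbon unit is installed without regiochemical ambiguity and finished by olefin metathesis. It sets out from 8 and returns at 10. Coupling of 8 with allyltributylstannane (Pd(PPh3)4, DMF, 95 °C) would give 7-acetoxy-3-(3,4-diacetoxy-5-prop-2-enylphenyl)-5-methoxychromen-4-one F5. Cross-metathesis of F5 with 2-methylbut-2-ene and second-generation Grubbs catalyst, (H2IMes)(PCy3)Cl2Ru=CHPh, in CH2Cl2 at 40 °C would give 10.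

**Step 7.**
- What may go wrong: methoxide may open ring C at C2. The catecholate may be oxidised by traces of air. Acidification on work-up may go too far and start chroman closure.
- Fallback: the acetates are replaced by silyl ethers, which are removed by buffered fluoride. It sets out from 7 and returns at 11. Silylation of 7 (TBSCl, imidazole, DMF) would give 3-[3-bromo-4,5-bis(tert-butyldimethylsilyloxy)phenyl]-7-(tert-butyldimethylsilyloxy)-5-methoxychromen-4-one F6. Stille coupling with 9 (Pd(PPh3)4, DMF, 95 °C) would give 3-[3,4-bis(tert-butyldimethylsilyloxy)-5-(3-methylbut-2-enyl)phenyl]-7-(tert-butyldimethylsilyloxy)-5-methoxychromen-4-one F7. Bu4NF buffered with AcOH in THF at 0 °C would give 11.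

## Further compounds

F1 | step 4 | 1-[2-methoxy-4,6-bis(methoxymethoxy)phenyl]ethanone | CC(=O)c1c(OCOC)cc(OCOC)cc1OC
F2 | step 4 | (E)-3-[3-bromo-4,5-bis(methoxymethoxy)phenyl]-1-[2-methoxy-4,6-bis(methoxymethoxy)phenyl]prop-2-en-1-one | COCOc1cc(OCOC)c(C(=O)/C=C/c2cc(Br)c(OCOC)c(OCOC)c2)c(OC)c1
F3 | step 4 | trans-[3-[3-bromo-4,5-bis(methoxymethoxy)phenyl]oxiran-2-yl]-[2-methoxy-4,6-bis(methoxymethoxy)phenyl]methanone (racemic; the 2S,3R enantiomer is drawn) | COCOc1cc(OCOC)c(C(=O)[C@H]2O[C@@H]2c3cc(Br)c(OCOC)c(OCOC)c3)c(OC)c1
F4 | step 4 | 2-[3-bromo-4,5-bis(methoxymethoxy)phenyl]-3-[2-methoxy-4,6-bis(methoxymethoxy)phenyl]-3-oxopropanal (racemic) | COCOc1cc(OCOC)c(C(=O)C(C=O)c2cc(Br)c(OCOC)c(OCOC)c2)c(OC)c1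
F5 | step 6 | 7-acetoxy-3-(3,4-diacetoxy-5-prop-2-enylphenyl)-5-methoxychromen-4-one | COc1cc(OC(C)=O)cc2occ(-c3cc(OC(C)=O)c(OC(C)=O)c(CC=C)c3)c(=O)c12
F6 | step 7 | 3-[3-bromo-4,5-bis(tert-butyldimethylsilyloxy)phenyl]-7-(tert-butyldimethylsilyloxy)-5-methoxychromen-4-one | COc1cc(O[Si](C)(C)C(C)(C)C)cc2occ(-c3cc(O[Si](C)(C)C(C)(C)C)c(O[Si](C)(C)C(C)(C)C)c(Br)c3)c(=O)c12
F7 | step 7 | 3-[3,4-bis(tert-butyldimethylsilyloxy)-5-(3-methylbut-2-enyl)phenyl]-7-(tert-butyldimethylsilyloxy)-5-methoxychromen-4-one | COc1cc(O[Si](C)(C)C(C)(C)C)cc2occ(-c3cc(O[Si](C)(C)C(C)(C)C)c(O[Si](C)(C)C(C)(C)C)c(CC=C(C)C)c3)c(=O)c12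
A1 | alternative 1 | 3-[3-bromo-5-(3-methylbut-2-enyl)-4-(triisopropylsilyloxy)phenyl]-5-methoxy-7-(triisopropylsilyloxy)chromen-4-one | COc1cc(O[Si](C(C)C)(C(C)C)C(C)C)cc2occ(-c3cc(Br)c(O[Si](C(C)C)(C(C)C)C(C)C)c(CC=C(C)C)c3)c(=O)c12
A2 | alternative 1 | 3-bromo-5-[5-methoxy-4-oxo-7-(triisopropylsilyloxy)chromen-3-yl]pyran-2-one | COc1cc(O[Si](C(C)C)(C(C)C)C(C)C)cc2occ(-c3cc(Br)c(=O)oc3)c(=O)c12
A3 | alternative 1 | triisopropyl(5-methylhex-4-en-1-ynoxy)silane | CC(C)=CCC#CO[Si](C(C)C)(C(C)C)C(C)C
A4 | alternative 2 | 3-[3,4-bis(methoxymethoxy)-5-(3-methylbut-2-enyl)phenyl]-5-methoxy-7-(methoxymethoxy)chromen-4-one | COCOc1cc(OC)c2c(c1)occ(-c1cc(OCOC)c(OCOC)c(CC=C(C)C)c1)c2=O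
A5 | alternative 2 | [3-methoxy-5-(methoxymethoxy)-2-(trimethylsilyl)phenyl] trifluoromethanesulfonate | COCOc1cc(OC)c([Si](C)(C)C)c(OS(=O)(=O)C(F)(F)F)c1
A6 | alternative 2 | (E)-2-[3,4-bis(methoxymethoxy)-5-(3-methylbut-2-enyl)phenyl]-3-methoxyprop-2-enoic acid | CO/C=C(/C(=O)O)c1cc(OCOC)c(OCOC)c(CC=C(C)C)c1
A7 | alternative 3 | 3-[3,4-bis(methoxymethoxy)-5-(3-methylbut-2-enyl)phenyl]-5,7-dihydroxychromen-4-one | Oc1cc(O)c2c(c1)occ(-c1cc(OCOC)c(OCOC)c(CC=C(C)C)c1)c2=O
A8 | alternative 3 | 3-[3,4-bis(methoxymethoxy)-5-(3-methylbut-2-enyl)phenyl]-7-methylpyrano[4,3-b]pyran-4,5-dione | Cc1cc2occ(-c3cc(OCOC)c(OCOC)c(CC=C(C)C)c3)c(=O)c2c(=O)o1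
A9 | alternative 3 | 4-hydroxy-6-methylpyran-2-one | Cc1cc(O)cc(=O)o1
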